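The data come from a simulation from invented constants.

The ratio to watch is r, the Q charged per G charged: 1.02 in autumn and 2.94 in midnight, so G is the smaller charge in each.

| setting | Saturday's | Sunday's | Tuesday's | autumn | midnight |
|---|---|---|---|---|---|
| G | 0.34 M | 0.34 M | 0.34 M | 0.34 M | 0.34 M |
| Q | 0.28 M | 0.53 M | 0.81 M | 0.347 M | 1.00 M |
| remark | run made earlier | run made earlier | run made earlier |  |  |
| time |  |  |  | 5.0 min | 5.0 min |

- Saturday's (time / min: E / %, G / %): 0.667: 51.3, 48.3; 1.33: 55.8, 44.4; 2.00: 60.0, 40.6; 3.00: 64.4, 35.4; 4.00: 67.1, 32.3
- Sunday's (time / min: E / %, G / %): 0.333: 65.1, 34.9; 0.833: 71.8, 29.5; 1.50: 76.3, 23.3; 2.50: 82.3, 17.3; 4.00: 89.0, 10.5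
- Tuesday's (time / min: E / %, G / %): 0.250: 73.9, 25.7; 0.500: 76.0, 23.1; 1.00: 81.3, 19.2; 2.00: 88.8, 11.3; 4.00: 95.4, 4.1

(scatter of a reading: 0.5 percentage points)

- each molecule carries two end groups: a chain counts once for every two ends that are left, dead ends included; the units are half of the end groups of the two monomers charged
- the numbers in the tables scatter with a standard deviation of 0.5 percentage points
- steps under discussion: G + Q <-> E + Z; Z -> L; Q -> D

1. which of the two ends with the longer chains by the average number of monomer units in a chain (unreacted monomers counted as chains of one) ("neither" if they lie within 10%) (autumn / midnight / neither)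
2. average number of monomer units in a chain (unreacted monomers counted as chains of one) at the end, autumn
3. average number of monomer units in a chain (unreacted monomers counted as chains of one) at the end, midnight

Write the balance of G in fractions of its charge: g + e = 1, with e the links. Each link removes 2 ends, so the average chain length is n = (1 + r)/(1 + r − 2e). At e = 1 this gives the length ceiling (1 + r)/(r − 1), which is 2.03 for midnight. For autumn it is 98.1, too high to help, so you bound e from the readings.

Midnight has more Q and more time than Tuesday's run, so Tuesday's last e is my lower bound. For autumn I work at 4.00 min, where e bends over as Q rises. The chord from Saturday's run to Sunday's therefore lies below autumn's e, and the extra minute only adds. The chord from Tuesday's run to Sunday's, extended back to autumn's Q, lies above it. To that I add a minute at Sunday's late rate of 0.0447 min⁻¹.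

| flask | e, low | e, high | n, low | n, high |
|---|---|---|---|---|
| autumn | 0.730 | 0.893 | 3.60 | 8.60 |
| midnight | 95.4% | 1 | 1.94 | 2.03 |

Autumn's low bound stands above midnight's ceiling, so I expect autumn to end with the longer chains.

The forecast gives autumn, with 4.5 for autumn and 2 for midnight, and adds of autumn: “This is sensitive to small errors.”

The flask gives autumn, with 4.57 for autumn and 2.00 for midnight, each inside my bracket.

    G + Q ⇌ E + Z (K = 0.993, k = 2.06 L mol⁻¹ s⁻¹)
    Z → L (k = 0.0166 s⁻¹)
    Q → D (k = 0.00112 s⁻¹)

Midnight's chains are short because of its excess of Q: at autumn's Q the same flask reaches 4.57 instead of 2.00. With e at 98.3%, midnight stands just under its ceiling of 2.03, and G, down to 1.68% of its charge against 46.9% for Q, is the limiting reagent of that flask. The neighbouring flask raises G to 0.85 M at midnight's Q, which brings r down to 1.18 and lifts the ceiling to 12.3. There e reaches 84.4%, and the chains average 4.45 units.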